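**Assumption:** the target is drawn as one enol tautomer of a 2-acyl-cyclohexane-1,3,5-trione; every trione below is written in that tautomer and CIP labels refer to it. Locants follow spiro[cyclohexane-1,5'-indene]: C1 spiro, C3' and C7' carbinols, C3a'/C7a' ring fusion.

## Retrosynthetic overview

1. Target ⇐ twofold Wittig isopropylidenation of a bis(2-oxoethyl) compound. The prenyl C=C bonds are made last and carried as allyl groups, because prenyl alkenes would not survive the radical hydration in line 2.
2. C7' tertiary alcohol ⇐ Markovnikov hydrogen-atom-transfer hydration of the C6'=C7' alkene of a spiro-hexahydroindene.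
3. Cyclohexene and cyclopentane rings, with C1, C3a' and C7a' ⇐ one intramolecular Diels–Alder reaction. The diene is the alkylidene-trione dienone formed in the same flask by Knoevenagel condensation; the dienophile is the vinyl group of the linalool-derived chain.
4. Components: 2-acetyl-4,4-diallyl trione (dearomatising C,C-diallylation of 2,4,6-trihydroxyacetophenone) and (R)-8-oxolinalool (SeO2 oxidation of (R)-linalool, which supplies C3').
5. Ring order: acyl-trione ring first (from the arene), then cyclohexene and cyclopentane together.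

## Route

**Step 1**
Reactants: 1 2,4,6-trihydroxyacetophenone; 2 allyl bromide (2.1 equiv)
Product: 3 2-acetyl-4,4-diallyl trione (enol form)
Conditions: NaOMe (2.2 equiv), MeOH, 0 °C → rt; chromatography
Reagents that add atoms: none
Why: Alkylative dearomatisation: in a protic medium the phloroglucinol anion is C-allylated, and the second allylation at the same ring carbon gives the non-aromatic, strongly acidic gem-diallyl β-triketone (the known behaviour of acylphloroglucinols with MeI or prenyl bromide); no stereocentre is formed.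

**Step 2**
Reactants: 4 (R)-(−)-linalool
Product: 5 (2E,6R)-6-hydroxy-2,6-dimethylocta-2,7-dienal
Conditions: SeO2 (1.1 equiv), 1,4-dioxane/EtOH, 80 °C
Reagents that add atoms: selenium dioxide, O=[Se]=O
Why: Riley allylic oxidation (ene then [2,3]-shift) takes the (E)-methyl of the trisubstituted alkene to the (E)-enal, while the monosubstituted vinyl group and the tertiary carbinol stereocentre are untouched.

**Step 3**
Reactants: 3 2-acetyl-4,4-diallyl trione; 5 (2E,6R)-6-hydroxy-2,6-dimethylocta-2,7-dienal
Product: 7 spiro-hexahydroindene Diels–Alder adduct, via alkylidene dienone 6 (not isolated)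
Conditions: ethylenediammonium diacetate (10 mol %), 4 Å MS, PhCl, 60 °C; then dilute to 0.01 M, BHT (cat.), 130 °C, sealed tube
Reagents that add atoms: none
Why: Proposed new method: Knoevenagel condensation at C6 of 3 gives the 2-alkenylidene-1,3-dione 6, whose acceptor-substituted diene (exocyclic C=C–C(Me)=CH) sits three atoms from the vinyl carbinol, so a type-1 intramolecular [4+2] (nona-1,3,8-triene pattern) closes cyclohexene and cyclopentane together and is the only irreversible intramolecular outlet (oxa-6π closure of 6 is reversible, and a hetero-Diels–Alder reaction with the vinyl group would need a trans-cycloheptene); the (E)-diene with an anti tether gives the trans ring fusion, the C3' centre from linalool directs the vinyl face with its C–O bond eclipsing the alkene (OH cis to C4'H2, methyl anti) to give 3a'S,7a'R, and C1 is set by which ring carbonyl lies inside the diene (the E/Z isomers of 6 equilibrate under the amine catalyst), so the 1S adduct is separated from its C1 epimer; closest known reaction types are domino Knoevenagel–hetero-Diels–Alder reactions of alkylidene-1,3-diones and thermal intramolecular Diels–Alder reactions of terminally activated nona-1,3,8-trienes.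

**Step 4**
Reactants: 7 spiro-hexahydroindene Diels–Alder adduct
Product: 8 C7' tertiary alcohol (diallyl diol)
Conditions: Mn(dpm)3 (0.3 equiv), PhSiH3 (2 equiv), O2 (1 atm), i-PrOH/CH2Cl2, 0 °C → rt; aqueous work-up
Reagents that add atoms: dioxygen, O=O
Why: Mukaiyama-type hydrogen-atom-transfer hydration: Mn–H delivers H• to C6' to give the tertiary C7' radical, which captures O2 on the face away from the axial spiro-ring carbonyl (equatorial C–O, 7'R); terminal monosubstituted allyl groups are much poorer hydrogen-atom acceptors than alkenes that give tertiary radicals.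

**Step 5**
Reactants: 8 C7' tertiary alcohol (diallyl diol)
Product: 9 bis(2-oxoethyl) dialdehyde
Conditions: OsO4 (2.5 mol %), NaIO4 (4.4 equiv), 2,6-lutidine, 1,4-dioxane/H2O (3:1), rt
Reagents that add atoms: sodium periodate, [Na+].[O-][I](=O)(=O)=O (oxygen delivered through catalytic osmium tetroxide, O=[Os](=O)(=O)=O)
Why: Lemieux–Johnson cleavage: the two unhindered terminal alkenes are dihydroxylated and cleaved, while the chelated electron-poor triketone enol and the tertiary alcohols are inert; no stereocentre is touched.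

**Step 6**
Reactants: 9 bis(2-oxoethyl) dialdehyde
Product: 10 target
Conditions: i-PrPPh3+ I− (7 equiv), n-BuLi (7 equiv), THF, 0 °C; then 9, −78 → 0 °C
Reagents that add atoms: isopropyltriphenylphosphonium iodide, CC(C)[P+](c1ccccc1)(c1ccccc1)c1ccccc1.[I-]
Why: Wittig olefination with the unstabilised isopropylidene ylide converts each CH2CHO arm into a prenyl group; the excess ylide absorbs the three acidic protons, the triketone enolate and the doubly neopentyl C6 ketone do not react, and no stereocentre is touched.

## Compound list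

1 | 2,4,6-trihydroxyacetophenone | CC(=O)c1c(O)cc(O)cc1O | starting material
2 | allyl bromide | C=CCBr | starting material
3 | 2-acetyl-3-hydroxy-4,4-di(prop-2-en-1-yl)cyclohex-2-ene-1,5-dione | CC(=O)C1=C(O)C(CC=C)(CC=C)C(=O)CC1=O | intermediate
4 | (R)-(−)-linalool, (3R)-3,7-dimethylocta-1,6-dien-3-ol | C=C[C@](C)(O)CCC=C(C)C | starting material
5 | (2E,6R)-6-hydroxy-2,6-dimethylocta-2,7-dienal | O=C/C(C)=C/CC[C@@](C)(O)C=C | intermediate
6 | 2-acetyl-3-hydroxy-6-[(2E,6R)-6-hydroxy-2,6-dimethylocta-2,7-dien-1-ylidene]-4,4-di(prop-2-en-1-yl)cyclohex-2-ene-1,5-dione (exocyclic C=C geometry mobile) | CC(=O)C1=C(O)C(CC=C)(CC=C)C(=O)C(=C/C(C)=C/CC[C@@](C)(O)C=C)C1=O | intermediate (not isolated)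
7 | (1S,3'R,3a'S,7a'R)-3-acetyl-3',4-dihydroxy-3',7'-dimethyl-5,5-di(prop-2-en-1-yl)-1',2',3',3a',4',7a'-hexahydrospiro[cyclohex-3-ene-1,5'-indene]-2,6-dione | CC(=O)C1=C(O)C(CC=C)(CC=C)C(=O)[C@@]2(C[C@H]3[C@@H](CC[C@@]3(C)O)C(C)=C2)C1=O | intermediate
8 | (1S,3'R,3a'S,7'R,7a'R)-3-acetyl-3',4,7'-trihydroxy-3',7'-dimethyl-5,5-di(prop-2-en-1-yl)octahydrospiro[cyclohex-3-ene-1,5'-indene]-2,6-dione | CC(=O)C1=C(O)C(CC=C)(CC=C)C(=O)[C@@]2(C[C@H]3[C@@H](CC[C@@]3(C)O)[C@](C)(O)C2)C1=O | intermediate
9 | 2,2'-[(1S,3'R,3a'S,7'R,7a'R)-3-acetyl-3',4,7'-trihydroxy-3',7'-dimethyl-2,6-dioxooctahydrospiro[cyclohex-3-ene-1,5'-indene]-5,5-diyl]diacetaldehyde | CC(=O)C1=C(O)C(CC=O)(CC=O)C(=O)[C@@]2(C[C@H]3[C@@H](CC[C@@]3(C)O)[C@](C)(O)C2)C1=O | intermediate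
10 | (1S,3'R,3a'S,7'R,7a'R)-3-acetyl-3',4,7'-trihydroxy-3',7'-dimethyl-5,5-bis(3-methylbut-2-en-1-yl)octahydrospiro[cyclohex-3-ene-1,5'-indene]-2,6-dione | CC(=O)C1=C(O)C(CC=C(C)C)(CC=C(C)C)C(=O)[C@@]2(C[C@H]3[C@@H](CC[C@@]3(C)O)[C@](C)(O)C2)C1=O | target

## Step count and risks

Total: 6 steps. Longest linear sequence: 5 steps (1 → 3 → 7 → 8 → 9 → 10).

**Step 3 (most likely to fail).** The cycloaddition must form a bond at the acceptor-bearing, fully substituted diene terminus and so gains little electronic help. The dienone can rest as its closed oxa-6π isomer, the allyl groups may undergo Cope shifts at 130 °C, and no strong bias is expected at C1, so a C1-epimer mixture (possibly near 1:1) and some cis-fused adduct are likely. The fallback sets out from 3 and returns at 8, replacing the cycloaddition by stepwise polar and radical ring closures. Commercial (R)-limonene 1,2-oxide is cleaved with periodic acid to (3R)-6-oxo-3-(prop-1-en-2-yl)heptanal F1. An L-proline-mediated 5-enolexo aldol closes the cyclopentane to (1S,2R,5R)-2-hydroxy-2-methyl-5-(prop-1-en-2-yl)cyclopentane-1-carbaldehyde F2; its aldol stereochemistry is assumed, not known. Reductive Knoevenagel alkylation of 3 with F2 and Hantzsch ester gives the C6-alkylated trione F3. Mn(OAc)3-catalysed aerobic 6-endo radical cyclisation of the trione radical onto the isopropenyl group, with O2 capture of the tertiary radical, gives the C7' hydroperoxide F4, which Me2S reduces to 8.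

**Step 4.** The allyl groups may be hydrated competitively, and the substrate's triketone may displace the ligands on manganese. The fallback sets out from 7 and returns at 9. Ring-closing metathesis (Grubbs II, CH2Cl2, 40 °C) ties the two allyl groups into the spiro-cyclopentene F5, whose 1,2-disubstituted alkene is essentially inert to hydrogen-atom transfer. The same Mn(dpm)3/PhSiH3/O2 hydration then gives the C7' alcohol F6, and OsO4/NaIO4 cleavage of the cyclopentene delivers dialdehyde 9 directly.

**Step 6.** The unprotected dialdehyde carries three acidic protons, can enolise and can close to a lactol, all of which may erode the double Wittig reaction. The fallback sets out from 9 and returns at 10, changing to a protect–olefinate–release sequence. TMSOTf/2,6-lutidine converts 9 into the tris(trimethylsilyl) derivative F7 (two tertiary silyl ethers and the triketone silyl enol ether). The Wittig reaction with 2.5 equiv of ylide gives the silylated diprenyl compound F8, and K2CO3/MeOH removes the three silyl groups to give 10.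

## Further compounds

F1 | step 3 | (3R)-6-oxo-3-(prop-1-en-2-yl)heptanal | O=CC[C@@H](CCC(C)=O)C(C)=C
F2 | step 3 | (1S,2R,5R)-2-hydroxy-2-methyl-5-(prop-1-en-2-yl)cyclopentane-1-carbaldehyde | O=C[C@H]1[C@@H](CC[C@@]1(C)O)C(C)=C
F3 | step 3 | 2-acetyl-3-hydroxy-6-{[(1S,2R,5R)-2-hydroxy-2-methyl-5-(prop-1-en-2-yl)cyclopentyl]methyl}-4,4-di(prop-2-en-1-yl)cyclohex-2-ene-1,5-dione | CC(=O)C1=C(O)C(CC=C)(CC=C)C(=O)C(C[C@H]2[C@@H](CC[C@@]2(C)O)C(C)=C)C1=O
F4 | step 3 | (1S,3'R,3a'S,7'R,7a'R)-3-acetyl-7'-hydroperoxy-3',4-dihydroxy-3',7'-dimethyl-5,5-di(prop-2-en-1-yl)octahydrospiro[cyclohex-3-ene-1,5'-indene]-2,6-dione | CC(=O)C1=C(O)C(CC=C)(CC=C)C(=O)[C@@]2(C[C@H]3[C@@H](CC[C@@]3(C)O)[C@](C)(OO)C2)C1=O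
F5 | step 4 | analogue of 7 in which the two allyl groups are closed to a spiro-cyclopent-3-ene at C5 (same 1S,3'R,3a'S,7a'R configuration) | CC(=O)C1=C(O)C2(CC=CC2)C(=O)[C@@]3(C[C@H]4[C@@H](CC[C@@]4(C)O)C(C)=C3)C1=O
F6 | step 4 | analogue of 8 in which the two allyl groups are closed to a spiro-cyclopent-3-ene at C5 (same 1S,3'R,3a'S,7'R,7a'R configuration) | CC(=O)C1=C(O)C2(CC=CC2)C(=O)[C@@]3(C[C@H]4[C@@H](CC[C@@]4(C)O)[C@](C)(O)C3)C1=O
F7 | step 6 | tris(trimethylsilyl) derivative of 9 (3'-O-TMS, 7'-O-TMS, 4-O-TMS enol ether) | CC(=O)C1=C(O[Si](C)(C)C)C(CC=O)(CC=O)C(=O)[C@@]2(C[C@H]3[C@@H](CC[C@@]3(C)O[Si](C)(C)C)[C@](C)(O[Si](C)(C)C)C2)C1=O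
F8 | step 6 | tris(trimethylsilyl) derivative of 10 (3'-O-TMS, 7'-O-TMS, 4-O-TMS enol ether) | CC(=O)C1=C(O[Si](C)(C)C)C(CC=C(C)C)(CC=C(C)C)C(=O)[C@@]2(C[C@H]3[C@@H](CC[C@@]3(C)O[Si](C)(C)C)[C@](C)(O[Si](C)(C)C)C2)C1=O
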